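**Strategy.** The dihydrobenzofuran that carries the 3,5-dihydroxyphenyl group (ring B) is closed at its aryl–oxygen bond, O1–C7a. C7a and C4 are the two ortho positions of C3a, so the precursor, an enantiopure 1,2,2-triarylethanol from hydrogenative dynamic kinetic resolution of a racemic α,α-diaryl ketone, carries a 2,6-dichloro-4-benzyloxyphenyl ring with homotopic chlorines. One palladium catalyst etherifies at either chlorine and then uses the survivor at C4 for ketone α-arylation, so ring B and the two-carbon handle for the styryl-bearing ring A arise in one pot. The same three operations with the enantiomeric catalyst build ring A; alkynylation, cis-semihydrogenation and debenzylation finish.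

Key step: step 5

Remark: the target is read as (2S,3S) in ring A and (2R,3R) in ring B, both 2,3-trans, with a Z alkene; benzofuran numbering is used for each ring, Bn = benzyl, RB = (2R,3R)-6-(benzyloxy)-2-[4-(benzyloxy)phenyl]-3-[3,5-bis(benzyloxy)phenyl]-2,3-dihydro-1-benzofuran-4-yl, and 1, 3, 5 and 13 are taken as catalogue compounds.

Step 1
Reactants: 1 4-bromo-3,5-dichlorophenol
Product: 2 5-(benzyloxy)-2-bromo-1,3-dichlorobenzene
Conditions: BnBr, K2CO3, DMF, rt
Reagents that add atoms: benzyl bromide BrCc1ccccc1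
Why: Williamson ether synthesis; the phenoxide is the only nucleophile present and the aryl halides are inert.

Step 2
Reactants: 2 5-(benzyloxy)-2-bromo-1,3-dichlorobenzene; 3 1-[4-(benzyloxy)phenyl]ethan-1-one (1.5 equiv)
Product: 4 1-[4-(benzyloxy)phenyl]-2-[4-(benzyloxy)-2,6-dichlorophenyl]ethan-1-one
Conditions: Pd2(dba)3 (1.5 mol%), Xantphos (3.6 mol%), NaOtBu, toluene, 80 °C
Reagents that add atoms: none
Why: Pd-catalysed ketone α-arylation (Buchwald–Hartwig type); oxidative addition should occur at C–Br only, the flanking C–Cl bonds being inert with this bisphosphine, and the hindered product should resist a second arylation.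

Step 3
Reactants: 4 1-[4-(benzyloxy)phenyl]-2-[4-(benzyloxy)-2,6-dichlorophenyl]ethan-1-one; 5 1,3-bis(benzyloxy)-5-bromobenzene
Product: 6 rac-1-[4-(benzyloxy)phenyl]-2-[4-(benzyloxy)-2,6-dichlorophenyl]-2-[3,5-bis(benzyloxy)phenyl]ethan-1-one
Conditions: Pd2(dba)3 (2 mol%), Xantphos (5 mol%), NaOtBu, toluene, 90 °C
Reagents that add atoms: none
Why: second Pd-catalysed α-arylation, now of the more acidic deoxybenzoin with an unhindered aryl bromide; the C2 centre forms racemic and stays base-labile, which the next step uses.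

Step 4
Reactants: 6 rac-1-[4-(benzyloxy)phenyl]-2-[4-(benzyloxy)-2,6-dichlorophenyl]-2-[3,5-bis(benzyloxy)phenyl]ethan-1-one
Product: 7 (1R,2R)-1-[4-(benzyloxy)phenyl]-2-[4-(benzyloxy)-2,6-dichlorophenyl]-2-[3,5-bis(benzyloxy)phenyl]ethan-1-ol
Conditions: trans-RuCl2[(S)-XylBINAP][(S)-DAIPEN] (1 mol%), KOtBu (0.2 equiv), H2 (10 atm), iPrOH/toluene, 30 °C
Reagents that add atoms: none
Why: Noyori asymmetric hydrogenation with dynamic kinetic resolution; KOtBu equilibrates the ketone enantiomers through the enolate, the (S,S) catalyst should give the (R)-carbinol as with simple aryl ketones, and it should reduce faster the enantiomer whose reacting face is the Felkin–Anh face anti to the perpendicular dichloroaryl group, which sets C2 as R.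

Step 5
Reactants: 7 (1R,2R)-1-[4-(benzyloxy)phenyl]-2-[4-(benzyloxy)-2,6-dichlorophenyl]-2-[3,5-bis(benzyloxy)phenyl]ethan-1-ol; 3 1-[4-(benzyloxy)phenyl]ethan-1-one (2.5 equiv)
Product: 9 1-[4-(benzyloxy)phenyl]-2-(RB)ethan-1-one, via 4-chlorodihydrobenzofuran 8 (not isolated)
Conditions: Pd2(dba)3 (2 mol%), tBuXPhos (8 mol%), Cs2CO3, toluene, 80 °C; then 3, XPhos (4 mol%), NaOtBu, 100 °C, same pot
Reagents that add atoms: none
Why: Pd(0) inserts into one of the two ortho C–Cl bonds, the caesium alkoxide replaces chloride on palladium to give a six-membered oxapalladacycle, and C–O reductive elimination forms O1–C7a; the surviving C4–Cl then enters the α-arylation cycle of the same palladium with the sodium enolate of 3 (oxidative addition, C-bound enolate, C–C reductive elimination). The closest known reaction types are the intramolecular Buchwald–Hartwig etherification of aryl chlorides by secondary alcohols and the Pd-catalysed α-arylation of aryl methyl ketones with aryl chlorides. The dihydrofuran ring closes in a 5-exo sense onto the arene through that six-membered palladacycle. No stereocentre is created: no bond to C2 or C3 is broken, so the (1R,2R) alcohol is carried with retention into the 2,3-trans (2R,3R) ring. Regioselectivity is built into the substrate, because the two chlorines flank C3a symmetrically and exchange by rotation about the C3–C3a bond, so either closure gives the same ring and leaves one chlorine at C4. The step needs C–O reductive elimination to beat β-hydride elimination of the secondary alkoxide and needs mono-arylation of 3; the bulky di-tert-butylbiarylphosphine, the intramolecular closure and the excess of 3 against an ortho-substituted aryl chloride should secure both.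

Step 6
Reactants: 9 1-[4-(benzyloxy)phenyl]-2-(RB)ethan-1-one; 2 5-(benzyloxy)-2-bromo-1,3-dichlorobenzene (1.3 equiv)
Product: 10 1-[4-(benzyloxy)phenyl]-2-[4-(benzyloxy)-2,6-dichlorophenyl]-2-(RB)ethan-1-one (both C2 epimers)
Conditions: Pd(OAc)2 (5 mol%), P(tBu)3·HBF4 (10 mol%), NaOtBu, toluene, 70 °C
Reagents that add atoms: none
Why: Pd-catalysed α-arylation with oxidative addition at the C–Br bond of 2; the new C2 centre forms as both epimers, which is harmless because they interconvert through the enolate in the next step.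

Step 7
Reactants: 10 1-[4-(benzyloxy)phenyl]-2-[4-(benzyloxy)-2,6-dichlorophenyl]-2-(RB)ethan-1-one (both C2 epimers)
Product: 11 (1S,2S)-1-[4-(benzyloxy)phenyl]-2-[4-(benzyloxy)-2,6-dichlorophenyl]-2-(RB)ethan-1-ol
Conditions: trans-RuCl2[(R)-XylBINAP][(R)-DAIPEN] (2 mol%), KOtBu (0.3 equiv), H2 (10 atm), iPrOH/toluene, 30 °C
Reagents that add atoms: none
Why: Noyori asymmetric hydrogenation with dynamic kinetic resolution as in step 4 with the enantiomeric catalyst; catalyst control should set the carbinol as S, and Felkin–Anh matching with the dichloroaryl group as the large substituent should select the 2S epimer, while the ring-B centres are untouched.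

Step 8
Reactants: 11 (1S,2S)-1-[4-(benzyloxy)phenyl]-2-[4-(benzyloxy)-2,6-dichlorophenyl]-2-(RB)ethan-1-ol
Product: 12 (2S,3S)-6-(benzyloxy)-2-[4-(benzyloxy)phenyl]-4-chloro-3-(RB)-2,3-dihydro-1-benzofuran
Conditions: Pd2(dba)3 (2 mol%), tBuXPhos (8 mol%), Cs2CO3, toluene, 80 °C
Reagents that add atoms: none
Why: intramolecular Buchwald–Hartwig etherification as in the first stage of step 5; either equivalent chlorine closes ring A with retention at both centres, giving the 2,3-trans (2S,3S) ring and leaving one chlorine at C4.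

Step 9
Reactants: 12 (2S,3S)-6-(benzyloxy)-2-[4-(benzyloxy)phenyl]-4-chloro-3-(RB)-2,3-dihydro-1-benzofuran; 13 1-(benzyloxy)-4-ethynylbenzene
Product: 14 (2S,3S)-6-(benzyloxy)-2-[4-(benzyloxy)phenyl]-4-{[4-(benzyloxy)phenyl]ethynyl}-3-(RB)-2,3-dihydro-1-benzofuran
Conditions: PdCl2(MeCN)2 (3 mol%), XPhos (9 mol%), Cs2CO3, MeCN, 90 °C, 13 added slowly
Reagents that add atoms: none
Why: copper-free Sonogashira coupling of an aryl chloride, enabled by the bulky biarylphosphine; no stereocentre is involved and the benzylic ring ethers are inert to carbonate.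

Step 10
Reactants: 14 (2S,3S)-6-(benzyloxy)-2-[4-(benzyloxy)phenyl]-4-{[4-(benzyloxy)phenyl]ethynyl}-3-(RB)-2,3-dihydro-1-benzofuran
Product: 15 (2S,3S)-6-(benzyloxy)-2-[4-(benzyloxy)phenyl]-4-{(Z)-2-[4-(benzyloxy)phenyl]ethenyl}-3-(RB)-2,3-dihydro-1-benzofuran (hepta-O-benzyl-cis-miyabenol C)
Conditions: H2 (1 atm), Lindlar catalyst, quinoline, EtOAc, rt, stopped at one equivalent
Reagents that add atoms: none
Why: Lindlar semihydrogenation; syn delivery of H2 on the poisoned palladium surface should give the Z-stilbene, and aryl benzyl ethers are not cleaved under these conditions.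

Step 11
Reactants: 15 hepta-O-benzyl-cis-miyabenol C
Product: 16 cis-miyabenol C
Conditions: BCl3 (excess), pentamethylbenzene, CH2Cl2, −78 °C, dark; MeOH quench at −78 °C
Reagents that add atoms: none
Why: Lewis-acid debenzylation of aryl benzyl ethers with pentamethylbenzene as non-basic benzyl-cation scavenger; at −78 °C the Z-alkene and the two trans 2-aryl-dihydrobenzofuran rings should survive, and no stereocentre is touched.

**Compound list**

1 | 4-bromo-3,5-dichlorophenol | Oc1cc(Cl)c(Br)c(Cl)c1 | starting material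
2 | 5-(benzyloxy)-2-bromo-1,3-dichlorobenzene | Clc1cc(OCc2ccccc2)cc(Cl)c1Br | intermediate
3 | 1-[4-(benzyloxy)phenyl]ethan-1-one | CC(=O)c1ccc(OCc2ccccc2)cc1 | starting material
4 | 1-[4-(benzyloxy)phenyl]-2-[4-(benzyloxy)-2,6-dichlorophenyl]ethan-1-one | O=C(Cc1c(Cl)cc(OCc2ccccc2)cc1Cl)c1ccc(OCc2ccccc2)cc1 | intermediate
5 | 1,3-bis(benzyloxy)-5-bromobenzene | Brc1cc(OCc2ccccc2)cc(OCc2ccccc2)c1 | starting material
6 | rac-1-[4-(benzyloxy)phenyl]-2-[4-(benzyloxy)-2,6-dichlorophenyl]-2-[3,5-bis(benzyloxy)phenyl]ethan-1-one | O=C(C(c1cc(OCc2ccccc2)cc(OCc2ccccc2)c1)c1c(Cl)cc(OCc2ccccc2)cc1Cl)c1ccc(OCc2ccccc2)cc1 | intermediate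
7 | (1R,2R)-1-[4-(benzyloxy)phenyl]-2-[4-(benzyloxy)-2,6-dichlorophenyl]-2-[3,5-bis(benzyloxy)phenyl]ethan-1-ol | O[C@@H](c1ccc(OCc2ccccc2)cc1)[C@H](c1cc(OCc2ccccc2)cc(OCc2ccccc2)c1)c1c(Cl)cc(OCc2ccccc2)cc1Cl | intermediate
8 | (2R,3R)-6-(benzyloxy)-2-[4-(benzyloxy)phenyl]-3-[3,5-bis(benzyloxy)phenyl]-4-chloro-2,3-dihydro-1-benzofuran | Clc1cc(OCc2ccccc2)cc2c1[C@@H](c1cc(OCc3ccccc3)cc(OCc3ccccc3)c1)[C@H](c1ccc(OCc3ccccc3)cc1)O2 | intermediate (not isolated)
9 | 1-[4-(benzyloxy)phenyl]-2-{(2R,3R)-6-(benzyloxy)-2-[4-(benzyloxy)phenyl]-3-[3,5-bis(benzyloxy)phenyl]-2,3-dihydro-1-benzofuran-4-yl}ethan-1-one | O=C(Cc1cc(OCc2ccccc2)cc2c1[C@@H](c1cc(OCc3ccccc3)cc(OCc3ccccc3)c1)[C@H](c1ccc(OCc3ccccc3)cc1)O2)c1ccc(OCc2ccccc2)cc1 | intermediate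
10 | 1-[4-(benzyloxy)phenyl]-2-[4-(benzyloxy)-2,6-dichlorophenyl]-2-(RB)ethan-1-one, both C2 epimers | O=C(C(c1c(Cl)cc(OCc2ccccc2)cc1Cl)c1cc(OCc2ccccc2)cc2c1[C@@H](c1cc(OCc3ccccc3)cc(OCc3ccccc3)c1)[C@H](c1ccc(OCc3ccccc3)cc1)O2)c1ccc(OCc2ccccc2)cc1 | intermediate
11 | (1S,2S)-1-[4-(benzyloxy)phenyl]-2-[4-(benzyloxy)-2,6-dichlorophenyl]-2-(RB)ethan-1-ol | O[C@H](c1ccc(OCc2ccccc2)cc1)[C@H](c1c(Cl)cc(OCc2ccccc2)cc1Cl)c1cc(OCc2ccccc2)cc2c1[C@@H](c1cc(OCc3ccccc3)cc(OCc3ccccc3)c1)[C@H](c1ccc(OCc3ccccc3)cc1)O2 | intermediate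
12 | (2S,3S)-6-(benzyloxy)-2-[4-(benzyloxy)phenyl]-4-chloro-3-(RB)-2,3-dihydro-1-benzofuran | Clc1cc(OCc2ccccc2)cc2c1[C@H](c1cc(OCc3ccccc3)cc3c1[C@@H](c1cc(OCc4ccccc4)cc(OCc4ccccc4)c1)[C@H](c1ccc(OCc4ccccc4)cc1)O3)[C@@H](c1ccc(OCc3ccccc3)cc1)O2 | intermediate
13 | 1-(benzyloxy)-4-ethynylbenzene | C#Cc1ccc(OCc2ccccc2)cc1 | starting material
14 | (2S,3S)-6-(benzyloxy)-2-[4-(benzyloxy)phenyl]-4-{[4-(benzyloxy)phenyl]ethynyl}-3-(RB)-2,3-dihydro-1-benzofuran | C(#Cc1ccc(OCc2ccccc2)cc1)c1cc(OCc2ccccc2)cc2c1[C@H](c1cc(OCc3ccccc3)cc3c1[C@@H](c1cc(OCc4ccccc4)cc(OCc4ccccc4)c1)[C@H](c1ccc(OCc4ccccc4)cc1)O3)[C@@H](c1ccc(OCc3ccccc3)cc1)O2 | intermediate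
15 | (2S,3S)-6-(benzyloxy)-2-[4-(benzyloxy)phenyl]-4-{(Z)-2-[4-(benzyloxy)phenyl]ethenyl}-3-(RB)-2,3-dihydro-1-benzofuran (hepta-O-benzyl-cis-miyabenol C) | c1ccccc1COc1ccc(/C=C\c2cc(OCc3ccccc3)cc3c2[C@H](c2cc(OCc4ccccc4)cc4c2[C@@H](c2cc(OCc5ccccc5)cc(OCc5ccccc5)c2)[C@H](c2ccc(OCc5ccccc5)cc2)O4)[C@@H](c2ccc(OCc4ccccc4)cc2)O3)cc1 | intermediate
16 | cis-miyabenol C, (2S,3S)-3-[(2R,3R)-3-(3,5-dihydroxyphenyl)-6-hydroxy-2-(4-hydroxyphenyl)-2,3-dihydro-1-benzofuran-4-yl]-2-(4-hydroxyphenyl)-4-[(Z)-2-(4-hydroxyphenyl)ethenyl]-2,3-dihydro-1-benzofuran-6-ol | Oc1ccc(/C=C\c2cc(O)cc3c2[C@H](c2cc(O)cc4c2[C@@H](c2cc(O)cc(O)c2)[C@H](c2ccc(O)cc2)O4)[C@@H](c2ccc(O)cc2)O3)cc1 | target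

**Totals.** Total step count: 11. Longest linear sequence: 11 steps (1 to 16).

**Steps most likely to fail**

Step 6. The C–C bond may not form: the ortho-substituted enolate of 9 has to reach a palladium centre that already carries a 2,6-dichloroaryl group, and conditions forcing enough for this crowded transmetalation may begin to activate C–Cl bonds (enolate O-arylation to a benzofuran). Fallback, reversed polarity: step 5 is stopped after its first stage and 8 is isolated. Palladium-catalysed hydroxylation of its C–Cl bond (KOH, Pd2(dba)3, tBuXPhos, dioxane/H2O, 100 °C) gives the phenol (2R,3R)-6-(benzyloxy)-2-[4-(benzyloxy)phenyl]-3-[3,5-bis(benzyloxy)phenyl]-2,3-dihydro-1-benzofuran-4-ol F1. Tf2O/pyridine converts it into the corresponding 4-yl trifluoromethanesulfonate F2. F2 is coupled with the enolate of deoxybenzoin 4 (Pd2(dba)3, Xantphos, K3PO4, toluene, 80 °C), conditions under which the triflate reacts and every C–Cl bond is left alone. The product is 10 and the route continues with step 7.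

Step 7. Substrate and catalyst control may be mismatched: the bulky ring-B aryl group instead of the dichloroaryl group may take the Felkin large position, so that the catalyst reduces the C2 epimer leading to the cis ring, or epimerisation at the crowded C2 may be slower than reduction. Fallback, thermodynamic correction at C2 of ring A, so that only C3 of ring A has to come from the reduction: setting out from 10, hydrogenation with the (S,S) catalyst of step 4 gives (1R,2S)-1-[4-(benzyloxy)phenyl]-2-[4-(benzyloxy)-2,6-dichlorophenyl]-2-(RB)ethan-1-ol F3. Ring closure under the conditions of step 8 gives the 2,3-cis compound (2R,3S)-6-(benzyloxy)-2-[4-(benzyloxy)phenyl]-4-chloro-3-(RB)-2,3-dihydro-1-benzofuran F4. TFA in CH2Cl2 (0 °C to rt) then epimerises C2 through the ring-opened 4-benzyloxybenzyl cation to the more stable 2,3-trans isomer, which is 12.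

Step 5. β-Hydride elimination of the palladium-bound secondary alkoxide (ketone 6 plus hydrodechlorination) may compete with C–O reductive elimination, and the catalyst may not survive into the second stage. Fallback, metal-free closure of the same bond by SNAr at a C–F bond: setting out from 3, α-arylation as in step 2 with 5-(benzyloxy)-2-bromo-1-chloro-3-fluorobenzene F5 (benzyl ether of purchased 4-bromo-3-chloro-5-fluorophenol, made as in step 1) gives 1-[4-(benzyloxy)phenyl]-2-[4-(benzyloxy)-2-chloro-6-fluorophenyl]ethan-1-one F6. Arylation with 5 as in step 3 gives rac-1-[4-(benzyloxy)phenyl]-2-[4-(benzyloxy)-2-chloro-6-fluorophenyl]-2-[3,5-bis(benzyloxy)phenyl]ethan-1-one F7. Hydrogenation as in step 4 gives (1R,2R)-1-[4-(benzyloxy)phenyl]-2-[4-(benzyloxy)-2-chloro-6-fluorophenyl]-2-[3,5-bis(benzyloxy)phenyl]ethan-1-ol F8. NaH in DMF at 70 °C then closes O1–C7a by addition–elimination at the C–F bond, where chloride is not displaced. This gives 8, which is isolated and arylated with 3 (Pd2(dba)3, XPhos, NaOtBu, toluene, 100 °C) to rejoin the route at 9.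

Further compounds
F1 | step 6 | (2R,3R)-6-(benzyloxy)-2-[4-(benzyloxy)phenyl]-3-[3,5-bis(benzyloxy)phenyl]-2,3-dihydro-1-benzofuran-4-ol | Oc1cc(OCc2ccccc2)cc2c1[C@@H](c1cc(OCc3ccccc3)cc(OCc3ccccc3)c1)[C@H](c1ccc(OCc3ccccc3)cc1)O2
F2 | step 6 | (2R,3R)-6-(benzyloxy)-2-[4-(benzyloxy)phenyl]-3-[3,5-bis(benzyloxy)phenyl]-2,3-dihydro-1-benzofuran-4-yl trifluoromethanesulfonate | FC(F)(F)S(=O)(=O)Oc1cc(OCc2ccccc2)cc2c1[C@@H](c1cc(OCc3ccccc3)cc(OCc3ccccc3)c1)[C@H](c1ccc(OCc3ccccc3)cc1)O2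
F3 | step 7 | (1R,2S)-1-[4-(benzyloxy)phenyl]-2-[4-(benzyloxy)-2,6-dichlorophenyl]-2-(RB)ethan-1-ol | O[C@@H](c1ccc(OCc2ccccc2)cc1)[C@H](c1c(Cl)cc(OCc2ccccc2)cc1Cl)c1cc(OCc2ccccc2)cc2c1[C@@H](c1cc(OCc3ccccc3)cc(OCc3ccccc3)c1)[C@H](c1ccc(OCc3ccccc3)cc1)O2
F4 | step 7 | (2R,3S)-6-(benzyloxy)-2-[4-(benzyloxy)phenyl]-4-chloro-3-(RB)-2,3-dihydro-1-benzofuran (2,3-cis) | Clc1cc(OCc2ccccc2)cc2c1[C@H](c1cc(OCc3ccccc3)cc3c1[C@@H](c1cc(OCc4ccccc4)cc(OCc4ccccc4)c1)[C@H](c1ccc(OCc4ccccc4)cc1)O3)[C@H](c1ccc(OCc3ccccc3)cc1)O2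
F5 | step 5 | 5-(benzyloxy)-2-bromo-1-chloro-3-fluorobenzene | Fc1cc(OCc2ccccc2)cc(Cl)c1Br
F6 | step 5 | 1-[4-(benzyloxy)phenyl]-2-[4-(benzyloxy)-2-chloro-6-fluorophenyl]ethan-1-one | O=C(Cc1c(F)cc(OCc2ccccc2)cc1Cl)c1ccc(OCc2ccccc2)cc1
F7 | step 5 | rac-1-[4-(benzyloxy)phenyl]-2-[4-(benzyloxy)-2-chloro-6-fluorophenyl]-2-[3,5-bis(benzyloxy)phenyl]ethan-1-one | O=C(C(c1cc(OCc2ccccc2)cc(OCc2ccccc2)c1)c1c(F)cc(OCc2ccccc2)cc1Cl)c1ccc(OCc2ccccc2)cc1
F8 | step 5 | (1R,2R)-1-[4-(benzyloxy)phenyl]-2-[4-(benzyloxy)-2-chloro-6-fluorophenyl]-2-[3,5-bis(benzyloxy)phenyl]ethan-1-ol | O[C@@H](c1ccc(OCc2ccccc2)cc1)[C@H](c1cc(OCc2ccccc2)cc(OCc2ccccc2)c1)c1c(F)cc(OCc2ccccc2)cc1Cl
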